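**Plan**
Feature: in ring A the pyran oxygen O1 is bonded to C8a, which is meta to the C5 and C7 methoxyls. The adjacent C8 (ortho to C7-OMe, para to C5-OMe) is the carbon that readily carries a halogen. A C8-C8a aryne, flanked by C7-OMe and bearing the C4-C3-C2-O chain on C4a, should take up oxygen at C8a.
Cuts: O1-C8a (ring C, aryne etherification), then C3-C4 (benzylation of a ring-B arylacetyl imide), then C1'-CH2 (zinc enolate arylation), the C6-prenyl bond (Claisen) and ring D (propargyl ether rearrangement).
Forward: ring D is fused onto ring B first (from 4-bromoresorcinol), and the ring-A benzylic bromide is made in parallel (from 5-bromo-2-hydroxy-4-methoxybenzaldehyde). The two are joined at C3-C4, and ring C closes last.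
Stereochemistry: the single centre C3 (R) is set in the enolate alkylation by (R)-4-benzyloxazolidin-2-one and is only carried through afterwards.

Key step: step 16

Remark: the target SMILES encodes (3R). From the alkylation product onwards the priority order CH2O (or C=O) > aryl > CH2-aryl holds, so the descriptor stays (R) with unchanged geometry. 3-Chloro-3-methylbut-1-yne, the chloride of 2-methylbut-3-yn-2-ol, is taken as a catalogue chemical.

Step 1
Reactants: 1 5-bromo-2-hydroxy-4-methoxybenzaldehyde; 2 3-chloro-3-methylbut-1-yne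
Product: 3 5-bromo-4-methoxy-2-[(2-methylbut-3-yn-2-yl)oxy]benzaldehyde
Conditions: CuCl2·2H2O (1 mol %), DBU, MeCN, 0 °C → rt
Reagents that add atoms: none
Why: Copper-catalysed propargylic etherification, in which DBU breaks the OH···O=C chelate and the phenoxide attacks the copper-activated tertiary propargylic chloride at oxygen, under conditions that leave the aldehyde and the aryl bromide inert.

Step 2
Reactants: 3 5-bromo-4-methoxy-2-[(2-methylbut-3-yn-2-yl)oxy]benzaldehyde
Product: 4 5-bromo-4-methoxy-2-[(2-methylbut-3-en-2-yl)oxy]benzaldehyde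
Conditions: H2 (1 atm), Pd/CaCO3 poisoned with Pb(OAc)2, quinoline, EtOAc, rt
Reagents that add atoms: none
Why: Lindlar semihydrogenation, in which the poisoned palladium surface reduces the terminal alkyne to the vinyl group and releases it before further hydrogen uptake, without cleaving C-Br or reducing the aldehyde.

Step 3
Reactants: 4 5-bromo-4-methoxy-2-[(2-methylbut-3-en-2-yl)oxy]benzaldehyde
Product: 5 5-bromo-2-hydroxy-4-methoxy-3-(3-methylbut-2-enyl)benzaldehyde
Conditions: toluene, 110 °C, sealed tube
Reagents that add atoms: none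
Why: Aromatic Claisen rearrangement, whose [3,3] shift can end only at C3 because the other ortho carbon bears the formyl group, whose allyl inversion turns the 1,1-dimethylallyl ether into the linear prenyl group, and which the gem-dimethyl substitution allows near 110 °C.

Step 4
Reactants: 5 5-bromo-2-hydroxy-4-methoxy-3-(3-methylbut-2-enyl)benzaldehyde
Product: 6 5-bromo-2,4-dimethoxy-3-(3-methylbut-2-enyl)benzaldehyde
Conditions: MeI, K2CO3, DMF, rt
Reagents that add atoms: iodomethane, CI
Why: Williamson methylation of a hindered but acidic phenol with an unhindered electrophile in a dipolar aprotic solvent, with no other alkylatable site in 5.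

Step 5
Reactants: 6 5-bromo-2,4-dimethoxy-3-(3-methylbut-2-enyl)benzaldehyde
Product: 7 [5-bromo-2,4-dimethoxy-3-(3-methylbut-2-enyl)phenyl]methanol
Conditions: NaBH4, MeOH, 0 °C
Reagents that add atoms: none
Why: Borohydride reduction of an aromatic aldehyde, which leaves the aryl bromide and the trisubstituted alkene untouched.

Step 6
Reactants: 7 [5-bromo-2,4-dimethoxy-3-(3-methylbut-2-enyl)phenyl]methanol
Product: 8 1-bromo-5-(bromomethyl)-2,4-dimethoxy-3-(3-methylbut-2-enyl)benzene
Conditions: CBr4, PPh3, CH2Cl2, 0 °C; used directly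
Reagents that add atoms: tetrabromomethane, BrC(Br)(Br)Br
Why: Appel reaction, in which bromide displaces the alkoxyphosphonium group under neutral conditions so that no HBr adds to the prenyl alkene, while the ring bromine and the two methoxyls twisted out of conjugation keep the benzylic bromide manageable.

Step 7
Reactants: 9 4-bromoresorcinol
Product: 10 2-bromo-5-(triisopropylsilyloxy)phenol
Conditions: iPr3SiCl (1.0 equiv), imidazole, CH2Cl2/DMF, 0 °C
Reagents that add atoms: chlorotriisopropylsilane, CC(C)[Si](Cl)(C(C)C)C(C)C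
Why: Sterically controlled monosilylation, in which the bulky silyl chloride reacts faster at the open hydroxyl para to bromine than at the hydroxyl crowded by the ortho bromine.

Step 8
Reactants: 10 2-bromo-5-(triisopropylsilyloxy)phenol; 2 3-chloro-3-methylbut-1-yne
Product: 11 [4-bromo-3-[(2-methylbut-3-yn-2-yl)oxy]phenoxy]triisopropylsilane
Conditions: CuCl2·2H2O (1 mol %), DBU, MeCN, 0 °C
Reagents that add atoms: none
Why: The same copper-catalysed propargylic etherification as in step 1, applied to the remaining acidic phenol, with the silyl ether stable to DBU.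

Step 9
Reactants: 11 [4-bromo-3-[(2-methylbut-3-yn-2-yl)oxy]phenoxy]triisopropylsilane
Product: 12 8-bromo-2,2-dimethyl-5-(triisopropylsilyloxy)-2H-chromene
Conditions: o-xylene, 140 °C
Reagents that add atoms: none
Why: Thermal aryl propargyl ether rearrangement (propargyl Claisen shift, 1,5-hydrogen shift, oxa-6π electrocyclisation), in which bromine blocks one ortho carbon so that ring D can close only onto the carbon between the two oxygens.

Step 10
Reactants: 12 8-bromo-2,2-dimethyl-5-(triisopropylsilyloxy)-2H-chromene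
Product: 13 ethyl 2-[2,2-dimethyl-5-(triisopropylsilyloxy)-2H-chromen-8-yl]acetate
Conditions: BrZnCH2CO2Et (from BrCH2CO2Et, Zn, cat. Me3SiCl, THF), Pd2(dba)3 (2 mol %), XPhos, THF, 65 °C
Reagents that add atoms: ethyl bromoacetate (used as its zinc reagent), CCOC(=O)CBr
Why: Negishi-type coupling of a Reformatsky reagent (palladium-catalysed α-arylation of a zinc ester enolate), in which the bulky biarylphosphine lets zerovalent palladium insert into the hindered electron-rich bromide and the nearly neutral zinc enolate spares the silyl ether and the chromene.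

Step 11
Reactants: 13 ethyl 2-[2,2-dimethyl-5-(triisopropylsilyloxy)-2H-chromen-8-yl]acetate
Product: 14 2-[2,2-dimethyl-5-(triisopropylsilyloxy)-2H-chromen-8-yl]acetic acid
Conditions: LiOH·H2O (1.5 equiv), THF/H2O, 0 °C → rt; dilute HCl to pH 4
Reagents that add atoms: lithium hydroxide, [Li+].[OH-]
Why: Saponification, in which the unhindered ethyl arylacetate should hydrolyse much faster than hydroxide attacks the triisopropylsilyl ether, which the neighbouring vinyl carbon of ring D screens further.

Step 12
Reactants: 14 2-[2,2-dimethyl-5-(triisopropylsilyloxy)-2H-chromen-8-yl]acetic acid; 15 (R)-4-benzyloxazolidin-2-one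
Product: 17 (4R)-4-benzyl-3-{2-[2,2-dimethyl-5-(triisopropylsilyloxy)-2H-chromen-8-yl]acetyl}oxazolidin-2-one, via mixed pivalic anhydride 16 (not isolated)
Conditions: t-BuCOCl, Et3N, THF, −20 °C; then LiCl, 15, −20 °C → rt
Reagents that add atoms: pivaloyl chloride, CC(C)(C)C(=O)Cl (its atoms stay only in 16)
Why: N-acylation of the oxazolidinone through a mixed anhydride with LiCl/Et3N activation, with attack at the less hindered arylacetyl carbonyl and no strong base needed.

Step 13
Reactants: 17 (4R)-4-benzyl-3-{2-[2,2-dimethyl-5-(triisopropylsilyloxy)-2H-chromen-8-yl]acetyl}oxazolidin-2-one; 8 1-bromo-5-(bromomethyl)-2,4-dimethoxy-3-(3-methylbut-2-enyl)benzene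
Product: 19 (4R)-4-benzyl-3-[(2R)-3-[5-bromo-2,4-dimethoxy-3-(3-methylbut-2-enyl)phenyl]-2-[2,2-dimethyl-5-(triisopropylsilyloxy)-2H-chromen-8-yl]propanoyl]oxazolidin-2-one, via sodium Z-enolate 18 (not isolated)
Conditions: NaN(SiMe3)2, THF, −78 °C; then 8, −78 → −30 °C
Reagents that add atoms: sodium bis(trimethylsilyl)amide, [Na]N([Si](C)(C)C)[Si](C)(C)C (sodium stays only in 18)
Why: Evans alkylation, in which the sodium-chelated Z-enolate 18 is attacked by the benzylic bromide on the face opposite the C4 benzyl group of the (R)-auxiliary, making the new centre (the future C3) R.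

Step 14
Reactants: 19 (4R)-4-benzyl-3-[(2R)-3-[5-bromo-2,4-dimethoxy-3-(3-methylbut-2-enyl)phenyl]-2-[2,2-dimethyl-5-(triisopropylsilyloxy)-2H-chromen-8-yl]propanoyl]oxazolidin-2-one
Product: 20 (2R)-3-[5-bromo-2,4-dimethoxy-3-(3-methylbut-2-enyl)phenyl]-2-[2,2-dimethyl-5-(triisopropylsilyloxy)-2H-chromen-8-yl]propan-1-ol
Conditions: LiBH4, MeOH (1 equiv), THF, 0 °C
Reagents that add atoms: none
Why: Reductive cleavage of the imide with LiBH4, in which hydride attacks the exocyclic carbonyl and releases the auxiliary without enolisation, so the centre is retained and the aryl bromide, alkenes and silyl ether survive.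

Step 15
Reactants: 20 (2R)-3-[5-bromo-2,4-dimethoxy-3-(3-methylbut-2-enyl)phenyl]-2-[2,2-dimethyl-5-(triisopropylsilyloxy)-2H-chromen-8-yl]propan-1-ol
Product: 21 (2R)-3-[5-bromo-2,4-dimethoxy-3-(3-methylbut-2-enyl)phenyl]-2-(5-hydroxy-2,2-dimethyl-2H-chromen-8-yl)propan-1-ol
Conditions: Bu4NF, AcOH, THF, 0 °C
Reagents that add atoms: none
Why: Fluoride desilylation, in which buffered Bu4NF cleaves the aryl silyl ether through Si-F bond formation and touches no other group.

Step 16
Reactants: 21 (2R)-3-[5-bromo-2,4-dimethoxy-3-(3-methylbut-2-enyl)phenyl]-2-(5-hydroxy-2,2-dimethyl-2H-chromen-8-yl)propan-1-ol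
Product: 24 kanzonol I, via dilithio aryne 22 (not isolated), via C8-lithiated chroman 23 (not isolated)
Conditions: LiTMP (5 equiv, from n-BuLi and a slight excess of 2,2,6,6-tetramethylpiperidine), THF (0.01 M), −78 → 0 °C; sat. aq NH4Cl
Reagents that add atoms: lithium 2,2,6,6-tetramethylpiperidide, [Li]N1C(C)(C)CCCC1(C)C (lithium stays only in 22 and 23)
Why: LiTMP first takes the phenol and alcohol protons and then removes C8a-H, the only hydrogen beside the C8 bromine (the side-chain lithium alkoxide should help to bring the base there), and loss of LiBr gives the C8-C8a aryne 22. The C2 alkoxide adds to C8a in the plane of ring A and leaves the aryllithium 23, whose carbanion at C8 sits between O1 and the C7 methoxyl and is protonated by tetramethylpiperidine or on quench. The closest known chemistry is the ring closure of haloarenes bearing a side-chain alkoxide through arynes made with amide bases (chromans, dihydrobenzofurans), together with the cine substitution of 2-haloanisoles, which gives meta products only. Ring C closes in a 6-exo-dig mode with the second aryne carbon C8 outside the new ring, whereas attack at C8 would demand a seven-membered endo closure. No stereocentre is formed, and C3 should keep its configuration because its benzylic hydrogen on the electron-rich phenoxide ring B is far less acidic than C8a-H. The step needs regioselective addition and capture ahead of the amine: the tether length and the inductive pull of the C7 methoxyl, which directs nucleophiles to the distal aryne carbon, both point to C8a, while the hindered amide, high dilution and temperatures not above 0 °C hold back amine addition, phenoxide arylation and metalation of the prenyl methylene.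

**Compound list**
1 | 5-bromo-2-hydroxy-4-methoxybenzaldehyde | COc1cc(O)c(C=O)cc1Br | starting material
2 | 3-chloro-3-methylbut-1-yne | C#CC(C)(C)Cl | starting material
3 | 5-bromo-4-methoxy-2-[(2-methylbut-3-yn-2-yl)oxy]benzaldehyde | COc1cc(OC(C)(C)C#C)c(C=O)cc1Br | intermediate
4 | 5-bromo-4-methoxy-2-[(2-methylbut-3-en-2-yl)oxy]benzaldehyde | COc1cc(OC(C)(C)C=C)c(C=O)cc1Br | intermediate
5 | 5-bromo-2-hydroxy-4-methoxy-3-(3-methylbut-2-enyl)benzaldehyde | COc1c(Br)cc(C=O)c(O)c1CC=C(C)C | intermediate
6 | 5-bromo-2,4-dimethoxy-3-(3-methylbut-2-enyl)benzaldehyde | COc1c(Br)cc(C=O)c(OC)c1CC=C(C)C | intermediate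
7 | [5-bromo-2,4-dimethoxy-3-(3-methylbut-2-enyl)phenyl]methanol | COc1c(Br)cc(CO)c(OC)c1CC=C(C)C | intermediate
8 | 1-bromo-5-(bromomethyl)-2,4-dimethoxy-3-(3-methylbut-2-enyl)benzene | COc1c(Br)cc(CBr)c(OC)c1CC=C(C)C | intermediate
9 | 4-bromoresorcinol | Oc1ccc(Br)c(O)c1 | starting material
10 | 2-bromo-5-(triisopropylsilyloxy)phenol | Oc1cc(O[Si](C(C)C)(C(C)C)C(C)C)ccc1Br | intermediate
11 | [4-bromo-3-[(2-methylbut-3-yn-2-yl)oxy]phenoxy]triisopropylsilane | C#CC(C)(C)Oc1cc(O[Si](C(C)C)(C(C)C)C(C)C)ccc1Br | intermediate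
12 | 8-bromo-2,2-dimethyl-5-(triisopropylsilyloxy)-2H-chromene | CC1(C)C=Cc2c(O[Si](C(C)C)(C(C)C)C(C)C)ccc(Br)c2O1 | intermediate
13 | ethyl 2-[2,2-dimethyl-5-(triisopropylsilyloxy)-2H-chromen-8-yl]acetate | CCOC(=O)Cc1ccc(O[Si](C(C)C)(C(C)C)C(C)C)c2c1OC(C)(C)C=C2 | intermediate
14 | 2-[2,2-dimethyl-5-(triisopropylsilyloxy)-2H-chromen-8-yl]acetic acid | OC(=O)Cc1ccc(O[Si](C(C)C)(C(C)C)C(C)C)c2c1OC(C)(C)C=C2 | intermediate
15 | (R)-4-benzyloxazolidin-2-one | O=C1OC[C@@H](Cc2ccccc2)N1 | starting material
16 | mixed anhydride of 14 with pivalic acid | CC(C)(C)C(=O)OC(=O)Cc1ccc(O[Si](C(C)C)(C(C)C)C(C)C)c2c1OC(C)(C)C=C2 | intermediate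
17 | (4R)-4-benzyl-3-{2-[2,2-dimethyl-5-(triisopropylsilyloxy)-2H-chromen-8-yl]acetyl}oxazolidin-2-one | O=C1OC[C@@H](Cc2ccccc2)N1C(=O)Cc1ccc(O[Si](C(C)C)(C(C)C)C(C)C)c2c1OC(C)(C)C=C2 | intermediate
18 | sodium (Z)-enolate of 17 | O=C1OC[C@@H](Cc2ccccc2)N1/C(O[Na])=C/c1ccc(O[Si](C(C)C)(C(C)C)C(C)C)c2c1OC(C)(C)C=C2 | intermediate
19 | (4R)-4-benzyl-3-[(2R)-3-[5-bromo-2,4-dimethoxy-3-(3-methylbut-2-enyl)phenyl]-2-[2,2-dimethyl-5-(triisopropylsilyloxy)-2H-chromen-8-yl]propanoyl]oxazolidin-2-one | COc1c(Br)cc(C[C@H](c2ccc(O[Si](C(C)C)(C(C)C)C(C)C)c3c2OC(C)(C)C=C3)C(=O)N2[C@H](Cc3ccccc3)COC2=O)c(OC)c1CC=C(C)C | intermediate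
20 | (2R)-3-[5-bromo-2,4-dimethoxy-3-(3-methylbut-2-enyl)phenyl]-2-[2,2-dimethyl-5-(triisopropylsilyloxy)-2H-chromen-8-yl]propan-1-ol | COc1c(Br)cc(C[C@H](c2ccc(O[Si](C(C)C)(C(C)C)C(C)C)c3c2OC(C)(C)C=C3)CO)c(OC)c1CC=C(C)C | intermediate
21 | (2R)-3-[5-bromo-2,4-dimethoxy-3-(3-methylbut-2-enyl)phenyl]-2-(5-hydroxy-2,2-dimethyl-2H-chromen-8-yl)propan-1-ol | COc1c(Br)cc(C[C@H](c2ccc(O)c3c2OC(C)(C)C=C3)CO)c(OC)c1CC=C(C)C | intermediate
22 | C8-C8a aryne as its dilithium alkoxide phenoxide | COC1=C(CC=C(C)C)C(OC)=C(C[C@H](c2ccc(O[Li])c3c2OC(C)(C)C=C3)CO[Li])C#C1 | intermediate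
23 | 8-lithio derivative of kanzonol I lithium phenoxide | COc1c([Li])c2c(c(OC)c1CC=C(C)C)C[C@H](c1ccc(O[Li])c3c1OC(C)(C)C=C3)CO2 | intermediate
24 | kanzonol I = (3R)-3-(5-hydroxy-2,2-dimethyl-2H-chromen-8-yl)-5,7-dimethoxy-6-(3-methylbut-2-enyl)chroman | COc1cc2c(c(OC)c1CC=C(C)C)C[C@H](c1ccc(O)c3c1OC(C)(C)C=C3)CO2 | target

**Step count**
Total steps: 16. The longest linear sequence is 10 steps: steps 1-6 and then 13-16 from 1. The branch from 9 through steps 7-16 is equally long.

**Steps most likely to fail**

**Step 16.**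
- Risks: slow removal of C8a-H, which lies between bromine and an alkyl group. Metalation of the doubly activated prenyl methylene with migration of the alkene. Capture of the aryne by the amine or by a second molecule.
- Fallback: the C8a anion is intercepted before LiBr is lost and the ring is closed at the other C-O bond. It sets out from 20.
- LiTMP is added at −78 °C in the presence of B(OiPr)3 (in situ trapping of the ortho-lithiated bromoarene). Hydrolysis should then give the C8a boronic acid F1.
- NaBO3·4H2O in THF/H2O oxidises it to the C8a phenol F2.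
- A Mitsunobu etherification (PPh3, DIAD, THF) joins this phenol oxygen to C2 and gives 8-bromo-O-triisopropylsilylkanzonol I F3.
- Bromine-lithium exchange (t-BuLi, THF, −78 °C) with a methanol quench gives O-triisopropylsilylkanzonol I F4.
- Bu4NF then returns to the route at 24.

**Step 13.**
- Risks: decay of the imide enolate by ketene loss. Solvolytic decomposition of the electron-rich benzylic bromide before C-C bond formation. Incomplete facial control with the ortho-substituted aryl group.
- Fallback: the covalent auxiliary is dropped and the acid itself is alkylated. It sets out from 14.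
- The dilithium enediolate is formed with n-BuLi together with a C2-symmetric chiral bis(lithium amide). This comes from N,N'-bis[1-phenyl-2-(piperidin-1-yl)ethyl]propane-1,3-diamine, used in the enantiomeric series that delivers the R acid.
- The enediolate is benzylated with 8 at −78 °C inside the mixed aggregate. This gives (2R)-3-[5-bromo-2,4-dimethoxy-3-(3-methylbut-2-enyl)phenyl]-2-[2,2-dimethyl-5-(triisopropylsilyloxy)-2H-chromen-8-yl]propanoic acid F5.
- LiAlH4 in THF at 0 °C reduces it and the route is rejoined at 20.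

**Step 1.**
- Risks: sluggish O-alkylation of the chelated, weakly nucleophilic salicylaldehyde phenoxide by a tertiary electrophile. Later heterolytic loss of the tert-allyl group is also possible.
- Fallback: the prenyl group is brought in by cross-coupling instead of rearrangement. It sets out from 1.
- Electrophilic iodination (N-iodosuccinimide, cat. CF3CO2H, MeCN) should enter at C3, the only free carbon ortho to both oxygens. This gives 5-bromo-2-hydroxy-3-iodo-4-methoxybenzaldehyde F6.
- MeI/K2CO3 gives 5-bromo-3-iodo-2,4-dimethoxybenzaldehyde F7.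
- A Stille coupling with tributyl(3-methylbut-2-enyl)stannane (Pd(PPh3)4, CuI, CsF, DMF, 45 °C) reacts at the iodide in preference to the bromide. It comes back to the route at 6.

**Further compounds**
F1 | step 16 | {2-bromo-6-[(2R)-3-hydroxy-2-[2,2-dimethyl-5-(triisopropylsilyloxy)-2H-chromen-8-yl]propyl]-3,5-dimethoxy-4-(3-methylbut-2-enyl)phenyl}boronic acid | COc1c(Br)c(B(O)O)c(C[C@H](c2ccc(O[Si](C(C)C)(C(C)C)C(C)C)c3c2OC(C)(C)C=C3)CO)c(OC)c1CC=C(C)C
F2 | step 16 | 2-bromo-6-[(2R)-3-hydroxy-2-[2,2-dimethyl-5-(triisopropylsilyloxy)-2H-chromen-8-yl]propyl]-3,5-dimethoxy-4-(3-methylbut-2-enyl)phenol | COc1c(Br)c(O)c(C[C@H](c2ccc(O[Si](C(C)C)(C(C)C)C(C)C)c3c2OC(C)(C)C=C3)CO)c(OC)c1CC=C(C)C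
F3 | step 16 | (3R)-8-bromo-5,7-dimethoxy-6-(3-methylbut-2-enyl)-3-[2,2-dimethyl-5-(triisopropylsilyloxy)-2H-chromen-8-yl]chroman | COc1c(Br)c2c(c(OC)c1CC=C(C)C)C[C@H](c1ccc(O[Si](C(C)C)(C(C)C)C(C)C)c3c1OC(C)(C)C=C3)CO2
F4 | step 16 | (3R)-5,7-dimethoxy-6-(3-methylbut-2-enyl)-3-[2,2-dimethyl-5-(triisopropylsilyloxy)-2H-chromen-8-yl]chroman | COc1cc2c(c(OC)c1CC=C(C)C)C[C@H](c1ccc(O[Si](C(C)C)(C(C)C)C(C)C)c3c1OC(C)(C)C=C3)CO2
F5 | step 13 | (2R)-3-[5-bromo-2,4-dimethoxy-3-(3-methylbut-2-enyl)phenyl]-2-[2,2-dimethyl-5-(triisopropylsilyloxy)-2H-chromen-8-yl]propanoic acid | COc1c(Br)cc(C[C@H](c2ccc(O[Si](C(C)C)(C(C)C)C(C)C)c3c2OC(C)(C)C=C3)C(=O)O)c(OC)c1CC=C(C)C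
F6 | step 1 | 5-bromo-2-hydroxy-3-iodo-4-methoxybenzaldehyde | COc1c(Br)cc(C=O)c(O)c1I
F7 | step 1 | 5-bromo-3-iodo-2,4-dimethoxybenzaldehyde | COc1c(Br)cc(C=O)c(OC)c1I
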